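**Plan**

1. Flavanone numbering is used throughout (O1, C2–C4, C4a, C5–C8, C8a; rings A, B, C). After the four phenols are masked as MOM ethers, ring C is cut at the aryl ether bond O1–C8a.
2. Enabling feature: ring A is a phloroglucinol whose oxygen-bearing carbons C5 and C8a are equivalent and both ortho to the C4 acyl carbon. One oxygen stays as C5–O, the other becomes the leaving group (C8a–OTf), and the ortho C4 carbonyl activates that bond towards palladium.
3. The open chain is then cut at C2–O (formal hydration of a chalcone) and at C2=C3 (Claisen–Schmidt), giving a ring-A acetophenone and a ring-B aldehyde. The three prenyl groups are cut back to phloroacetophenone and 2,4-dihydroxybenzaldehyde.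
4. Forward: rings A and B are C-prenylated and protected separately and joined as the chalcone. The free ortho hydroxyl is triflated, the C2 oxygen is installed, ring C is closed, and the MOM groups are removed last.
5. Stereochemistry: C2 (S) is set by ligand-controlled copper-catalysed conjugate borylation followed by stereoretentive C–B oxidation. The ring closure breaks no bond at C2, so the configuration is carried into the target.
6. Abbreviations: MOM = methoxymethyl, prenyl = 3-methylbut-2-en-1-yl, Tf = trifluoromethanesulfonyl, Bpin = 4,4,5,5-tetramethyl-1,3,2-dioxaborolan-2-yl.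

Key step: step 8

Remark (assumption): the ligand hand named in step 7 is taken to be the one that delivers boron to the face of C2 that gives the S boronate. If the first run shows the opposite sense, the mirror-image ligand is used and nothing else changes.

**Route**

Step 1
Reactants: 1 1-(2,4,6-trihydroxyphenyl)ethanone
Product: 2 1-[2,4,6-trihydroxy-3,5-bis(3-methylbut-2-en-1-yl)phenyl]ethanone
Conditions: prenyl bromide (2.1 equiv), 10% aq. KOH, 0 °C → rt
Reagents that add atoms: prenyl bromide (1-bromo-3-methylbut-2-ene), CC(C)=CCBr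
Why: Phenoxide C-alkylation (C-prenylation) of an acylphloroglucinol: in water the oxygens are solvated and the allylic bromide should be taken up by C3 and C5, the only free ring carbons, to give the 3,5-diprenyl compound.

Step 2
Reactants: 2 1-[2,4,6-trihydroxy-3,5-diprenylphenyl]ethanone
Product: 3 1-[2-hydroxy-4,6-bis(methoxymethoxy)-3,5-bis(3-methylbut-2-en-1-yl)phenyl]ethanone
Conditions: MOMCl (2.3 equiv), i-Pr2NEt, CH2Cl2, 0 °C → rt
Reagents that add atoms: chloromethyl methyl ether (MOMCl), COCCl
Why: Williamson-type MOM ether formation: the C4 hydroxyl and one of the two equivalent ortho hydroxyls should react, while the last ortho hydroxyl is held in a hydrogen bond to the acetyl carbonyl and stays free under amine-base conditions.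

Step 3
Reactants: 4 2,4-dihydroxybenzaldehyde
Product: 5 2,4-dihydroxy-3-(3-methylbut-2-en-1-yl)benzaldehyde
Conditions: prenyl bromide (1.1 equiv), 10% aq. KOH, 0 °C → rt
Reagents that add atoms: prenyl bromide (1-bromo-3-methylbut-2-ene), CC(C)=CCBr
Why: Phenoxide C-alkylation: C3 lies between the two hydroxyls and is the most nucleophilic ring carbon in aqueous base, the established entry to 3-prenyl-2,4-dihydroxybenzaldehyde.

Step 4
Reactants: 5 2,4-dihydroxy-3-prenylbenzaldehyde
Product: 6 2,4-bis(methoxymethoxy)-3-(3-methylbut-2-en-1-yl)benzaldehyde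
Conditions: NaH (2.5 equiv), MOMCl (2.5 equiv), DMF, 0 °C → rt
Reagents that add atoms: chloromethyl methyl ether (MOMCl), COCCl
Why: Williamson-type MOM protection; NaH is used so that the hydroxyl chelated to the aldehyde is etherified as well.

Step 5
Reactants: 3 1-[2-hydroxy-4,6-bis(methoxymethoxy)-3,5-diprenylphenyl]ethanone; 6 2,4-bis(methoxymethoxy)-3-prenylbenzaldehyde
Product: 7 (2E)-3-[2,4-bis(methoxymethoxy)-3-prenylphenyl]-1-[2-hydroxy-4,6-bis(methoxymethoxy)-3,5-diprenylphenyl]prop-2-en-1-one
Conditions: KOH (excess), EtOH–H2O, rt; dilute acid work-up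
Reagents that add atoms: none
Why: Claisen–Schmidt (crossed aldol) condensation: the enolate of the methyl ketone adds to the non-enolisable aldehyde and E1cB loss of water should give the (E)-enone, the free ortho hydroxyl being carried as its phenoxide.

Step 6
Reactants: 7 the 2'-hydroxychalcone
Product: 8 2-{(2E)-3-[2,4-bis(methoxymethoxy)-3-prenylphenyl]prop-2-enoyl}-3,5-bis(methoxymethoxy)-4,6-diprenylphenyl trifluoromethanesulfonate
Conditions: Tf2O (1.2 equiv), pyridine, CH2Cl2, −20 → 0 °C
Reagents that add atoms: trifluoromethanesulfonic anhydride (Tf2O), O=S(=O)(OS(=O)(=O)C(F)(F)F)C(F)(F)F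
Why: O-Sulfonylation of the only free hydroxyl, the hydrogen-bonded phenol on the carbon that becomes C8a, turns this oxygen into the leaving group for the ring closure.

Step 7
Reactants: 8 the chalcone triflate
Product: 10 2-{(3S)-3-[2,4-bis(methoxymethoxy)-3-prenylphenyl]-3-hydroxypropanoyl}-3,5-bis(methoxymethoxy)-4,6-diprenylphenyl trifluoromethanesulfonate, via (S)-β-boryl ketone 9 (not isolated)
Conditions: CuCl (5 mol%), NaOt-Bu (10 mol%), Josiphos ligand (R)-1-[(S)-2-(diphenylphosphino)ferrocenyl]ethyldicyclohexylphosphine (6 mol%), B2pin2 (1.1 equiv), MeOH (2 equiv), THF, rt; then NaBO3·4H2O, THF–H2O, 0 °C → rt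
Reagents that add atoms: bis(pinacolato)diboron (B2pin2), CC1(C)OB(OC1(C)C)B1OC(C)(C)C(C)(C)O1 (boron group of 9); NaBO3·4H2O (sodium perborate), [Na+].[O-]OB=O (hydroxyl oxygen of 10)
Why: Copper-catalysed enantioselective conjugate borylation (β-boration): the chiral phosphine–copper boryl species should add to the enone β-carbon (C2) with ligand-controlled facial selectivity, methanol turns over the copper enolate, and perborate oxidation replaces boron by oxygen with retention, so the S configuration at C2 is set here.

Step 8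
Reactants: 10 the (S)-β-hydroxy ketone triflate
Product: 11 (2S)-2-[2,4-bis(methoxymethoxy)-3-prenylphenyl]-5,7-bis(methoxymethoxy)-6,8-diprenyl-2,3-dihydro-4H-chromen-4-one
Conditions: Pd2(dba)3 (2.5 mol%), RockPhos (2-di-tert-butylphosphino-3-methoxy-6-methyl-2',4',6'-triisopropylbiphenyl, 6 mol%), K3PO4 (2 equiv), toluene, 70 °C
Reagents that add atoms: none
Why: Zerovalent palladium inserts into the C8a–OTf bond of ring A, an oxidative addition accelerated by the ortho C4 carbonyl; the C2 hydroxyl then binds palladium, is deprotonated by the insoluble phosphate, and C(aryl)–O reductive elimination forms O1–C8a. The closest known reaction type is the intramolecular Buchwald–Hartwig etherification of aryl halides and sulfonates with secondary alcohols. Ring C closes as a six-membered ring by reductive elimination from a seven-membered aryl palladium alkoxide. No stereocentre is formed: C2 should keep its S configuration because neither the C2–O1 nor the C2–H bond is broken and no free alkoxide, the species that would undergo retro-aldol cleavage, is generated. The step needs C–O reductive elimination to outrun β-hydride elimination and base-induced dehydration of the β-hydroxy ketone; the bulky di-tert-butyl biaryl phosphine, the electron-poor acyl-substituted aryl group on palladium and the weak heterogeneous base are chosen to secure this. Site selectivity is not an issue, because the other ortho oxygen (C5–O) is a MOM ether and only one triflate is present.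

Step 9
Reactants: 11 the tetra-MOM (2S)-flavanone
Product: 12 (2S)-2-[2,4-dihydroxy-3-(3-methylbut-2-en-1-yl)phenyl]-5,7-dihydroxy-6,8-bis(3-methylbut-2-en-1-yl)-2,3-dihydro-4H-chromen-4-one
Conditions: 3 M HCl, MeOH, rt → 40 °C; work-up without base
Reagents that add atoms: none
Why: Acid-catalysed acetal exchange (MOM cleavage) with methanol as acceptor should free the four phenols, since dilute acid near room temperature is known to spare prenyl groups and C2 is not expected to ionise under these conditions.

**Compound list**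

1 | 1-(2,4,6-trihydroxyphenyl)ethanone (phloroacetophenone) | CC(=O)c1c(O)cc(O)cc1O | starting material
2 | 1-[2,4,6-trihydroxy-3,5-bis(3-methylbut-2-en-1-yl)phenyl]ethanone | CC(=O)c1c(O)c(CC=C(C)C)c(O)c(CC=C(C)C)c1O | intermediate
3 | 1-[2-hydroxy-4,6-bis(methoxymethoxy)-3,5-bis(3-methylbut-2-en-1-yl)phenyl]ethanone | CC(=O)c1c(O)c(CC=C(C)C)c(OCOC)c(CC=C(C)C)c1OCOC | intermediate
4 | 2,4-dihydroxybenzaldehyde | O=Cc1ccc(O)cc1O | starting material
5 | 2,4-dihydroxy-3-(3-methylbut-2-en-1-yl)benzaldehyde | O=Cc1ccc(O)c(CC=C(C)C)c1O | intermediate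
6 | 2,4-bis(methoxymethoxy)-3-(3-methylbut-2-en-1-yl)benzaldehyde | O=Cc1ccc(OCOC)c(CC=C(C)C)c1OCOC | intermediate
7 | (2E)-3-[2,4-bis(methoxymethoxy)-3-(3-methylbut-2-en-1-yl)phenyl]-1-[2-hydroxy-4,6-bis(methoxymethoxy)-3,5-bis(3-methylbut-2-en-1-yl)phenyl]prop-2-en-1-one | CC(C)=CCc1c(OCOC)ccc(/C=C/C(=O)c2c(O)c(CC=C(C)C)c(OCOC)c(CC=C(C)C)c2OCOC)c1OCOC | intermediate
8 | 2-{(2E)-3-[2,4-bis(methoxymethoxy)-3-(3-methylbut-2-en-1-yl)phenyl]prop-2-enoyl}-3,5-bis(methoxymethoxy)-4,6-bis(3-methylbut-2-en-1-yl)phenyl trifluoromethanesulfonate | CC(C)=CCc1c(OCOC)ccc(/C=C/C(=O)c2c(OS(=O)(=O)C(F)(F)F)c(CC=C(C)C)c(OCOC)c(CC=C(C)C)c2OCOC)c1OCOC | intermediate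
9 | 2-{(3S)-3-[2,4-bis(methoxymethoxy)-3-(3-methylbut-2-en-1-yl)phenyl]-3-(4,4,5,5-tetramethyl-1,3,2-dioxaborolan-2-yl)propanoyl}-3,5-bis(methoxymethoxy)-4,6-bis(3-methylbut-2-en-1-yl)phenyl trifluoromethanesulfonate | CC(C)=CCc1c(OCOC)ccc([C@@H](B3OC(C)(C)C(C)(C)O3)CC(=O)c2c(OS(=O)(=O)C(F)(F)F)c(CC=C(C)C)c(OCOC)c(CC=C(C)C)c2OCOC)c1OCOC | intermediate
10 | 2-{(3S)-3-[2,4-bis(methoxymethoxy)-3-(3-methylbut-2-en-1-yl)phenyl]-3-hydroxypropanoyl}-3,5-bis(methoxymethoxy)-4,6-bis(3-methylbut-2-en-1-yl)phenyl trifluoromethanesulfonate | CC(C)=CCc1c(OCOC)ccc([C@@H](O)CC(=O)c2c(OS(=O)(=O)C(F)(F)F)c(CC=C(C)C)c(OCOC)c(CC=C(C)C)c2OCOC)c1OCOC | intermediate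
11 | (2S)-2-[2,4-bis(methoxymethoxy)-3-(3-methylbut-2-en-1-yl)phenyl]-5,7-bis(methoxymethoxy)-6,8-bis(3-methylbut-2-en-1-yl)-2,3-dihydro-4H-chromen-4-one | CC(C)=CCc1c(OCOC)ccc([C@@H]2CC(=O)c3c(OCOC)c(CC=C(C)C)c(OCOC)c(CC=C(C)C)c3O2)c1OCOC | intermediate
12 | (2S)-2-[2,4-dihydroxy-3-(3-methylbut-2-en-1-yl)phenyl]-5,7-dihydroxy-6,8-bis(3-methylbut-2-en-1-yl)-2,3-dihydro-4H-chromen-4-one | CC(C)=CCc1c(O)ccc([C@@H]2CC(=O)c3c(O)c(CC=C(C)C)c(O)c(CC=C(C)C)c3O2)c1O | target

**Step count and risks**

Total step count: 9. Longest linear sequence: 7 steps (steps 1, 2, 5, 6, 7, 8, 9 from compound 1; the branch from compound 4 is equally long).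

Steps most likely to fail:

1. Step 8 (ring closure). β-Hydride elimination from the palladium alkoxide at the electron-rich benzylic carbinol, or base-induced dehydration of the β-hydroxy ketone, may outrun C–O reductive elimination. The fallback sets out from 10 and returns at 11. The triflate is exchanged for boron by Miyaura borylation (PdCl2(dppf), B2pin2, KOAc, dioxane, 80 °C) to give the aryl pinacol boronate of the β-hydroxy ketone F1. The same O1–C8a bond is then formed by copper-promoted oxidative etherification of the Chan–Lam type (Cu(OAc)2, pyridine, 4 Å molecular sieves, air, CH2Cl2, rt), which runs under nearly neutral conditions without a palladium alkoxide and should give 11.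

2. Step 7 (C2 oxygen and configuration). Facial selectivity of the boryl-copper addition may be poor on the hindered, twisted enone, or peroxide may attack the triflate sulfur during the oxidation. The fallback sets out from 8 and returns at 10. Catalytic asymmetric nucleophilic epoxidation of the enone (La(O-iPr)3, BINOL of the hand that gives the 2S,3R product, Ph3As=O, t-BuOOH, 4 Å molecular sieves, THF, rt) should give the (2S,3R)-epoxy ketone F2. Regioselective reductive opening of the Cα–O bond (PhSeSePh, NaBH4, AcOH, EtOH, 0 °C) leaves the Cβ–O bond and its configuration untouched and should give 10.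

3. Step 1 (double C-prenylation of ring A). Over-alkylation to the geminal 3,3-diprenyl (dearomatised) product and O-alkylation may leave little of the 3,5-isomer. The fallback sets out from 1 and returns at 3. Both free ring positions are iodinated (N-iodosuccinimide, DMF, 0 °C) to give the 3,5-diiodo triol F3, which is bis-protected (MOMCl, i-Pr2NEt, CH2Cl2) to give the diiodo bis-MOM ether F4. Double Stille coupling with tributyl(3-methylbut-2-en-1-yl)stannane (Pd(PPh3)4, DMF, 90 °C) should then give 3 without passing through 2.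

**Further compounds**

F1 | step 8 | (3S)-3-[2,4-bis(methoxymethoxy)-3-(3-methylbut-2-en-1-yl)phenyl]-1-[2,4-bis(methoxymethoxy)-3,5-bis(3-methylbut-2-en-1-yl)-6-(4,4,5,5-tetramethyl-1,3,2-dioxaborolan-2-yl)phenyl]-3-hydroxypropan-1-one | CC(C)=CCc1c(OCOC)ccc([C@@H](O)CC(=O)c2c(B3OC(C)(C)C(C)(C)O3)c(CC=C(C)C)c(OCOC)c(CC=C(C)C)c2OCOC)c1OCOC
F2 | step 7 | 2-({(2S,3R)-3-[2,4-bis(methoxymethoxy)-3-(3-methylbut-2-en-1-yl)phenyl]oxiran-2-yl}carbonyl)-3,5-bis(methoxymethoxy)-4,6-bis(3-methylbut-2-en-1-yl)phenyl trifluoromethanesulfonate | CC(C)=CCc1c(OCOC)ccc([C@H]2O[C@@H]2C(=O)c3c(OS(=O)(=O)C(F)(F)F)c(CC=C(C)C)c(OCOC)c(CC=C(C)C)c3OCOC)c1OCOC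
F3 | step 1 | 1-(2,4,6-trihydroxy-3,5-diiodophenyl)ethanone | CC(=O)c1c(O)c(I)c(O)c(I)c1O
F4 | step 1 | 1-[2-hydroxy-3,5-diiodo-4,6-bis(methoxymethoxy)phenyl]ethanone | CC(=O)c1c(O)c(I)c(OCOC)c(I)c1OCOC
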